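**Plan**
Retrosynthesis: the acetate and the C7 ketone are set last. The enol ether C14=C15 is traced back to a spiro-γ-lactone (C15=O). The lactone is cut at O–C16, giving a C16 methyl group and a C15 carboxylic acid. The oxolane is cut at C9–O, giving an 8β,9β-epoxide and the 13-OH.
What remains is (+)-manool, a chiral-pool labdane that already holds all twenty skeletal carbons: its vinyl group is C14–C15, its C13 methyl is C16, and its carbinol oxygen becomes the oxolane oxygen.
Forward order of rings: decalin (given), then oxolane C9–O–C13–C12–C11 (step 5), then the five-membered ring O–C16–C13–C14–C15 (step 9, last ring), then lactone to enol ether, C7 ketone and acetate.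
Stereochemistry: C5, C10 and C13 come from manool, and no bond to C13 is ever broken. The 7β-OH comes from axial hydride delivery and steers the epoxide to the β face (C8). Anti 5-exo opening by the tethered 13-OH fixes C9.
Enabling feature: the spiro carbon C13 is fully substituted (O9, C12, C14, C16). A carboxylate at C15 therefore has no β-hydrogen and finds only one methyl group, C16, at its γ position. The ring oxygen can be stitched between C15 and the unactivated C16–H by directed C–H functionalization, so the quaternary spiro centre need not be built.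

Key step: step 9

Remark: labdane numbering is used (C17 = methyl on C8, C20 = methyl on C10, C16 = one-carbon and C14–C15 = two-carbon substituent on C13). (+)-Manool is taken as a commercial natural product.

Step 1
Reactants: 1 (+)-manool, (13R)-labda-8(17),14-dien-13-ol
Product: 2 7α-hydroxymanool, (13R)-labda-8(17),14-diene-7α,13-diol
Conditions: SeO2 (0.5 equiv), t-BuOOH (decane, 3 equiv), CH2Cl2, 0 °C → rt
Reagents that add atoms: tert-butyl hydroperoxide, CC(C)(C)OO (its oxygen reaches C7 by way of selenium dioxide, O=[Se]=O)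
Why: Riley allylic hydroxylation (ene reaction, then [2,3]-shift) can engage only the C8=C17 olefin, because the vinyl group has no allylic hydrogen, and should place oxygen on C7 from the open α face, a stereocentre that step 2 erases.

Step 2
Reactants: 2 7α-hydroxymanool
Product: 3 (13R)-13-hydroxylabda-8(17),14-dien-7-one (α-methylene ketone)
Conditions: Dess–Martin periodinane (1.2 equiv), pyridine (3 equiv), CH2Cl2, 0 °C → rt
Reagents that add atoms: none
Why: Dess–Martin oxidation converts the secondary allylic alcohol into the enone under buffered, near-neutral conditions that leave the tertiary allylic alcohol and both olefins alone.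

Step 3
Reactants: 3 (13R)-13-hydroxylabda-8(17),14-dien-7-one
Product: 4 (13R)-13-hydroxylabda-8,14-dien-7-one (tetrasubstituted endocyclic enone)
Conditions: RhCl(PPh3)3 (5 mol %), Et3SiH (15 mol %), toluene, 90 °C
Reagents that add atoms: none
Why: Rhodium hydride addition and β-hydride elimination (exo-to-endo enone isomerization, known for α-methylene ketones and lactones) runs under equilibrium control in a neutral medium to the conjugated C8=C9 enone, while the vinyl group cannot migrate because C13 bears no hydrogen and the C9 stereocentre is given up on purpose.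

Step 4
Reactants: 4 (13R)-13-hydroxylabda-8,14-dien-7-one
Product: 5 (13R)-labda-8,14-diene-7β,13-diol
Conditions: NaBH4, CeCl3·7H2O, MeOH, −40 → 0 °C
Reagents that add atoms: none
Why: In this Luche 1,2-reduction hydride should add axially from the α face, away from the C20 methyl, to give the pseudo-equatorial 7β-alcohol, as with steroidal 4-en-3-ones and 8-en-7-ones.

Step 5
Reactants: 5 (13R)-labda-8,14-diene-7β,13-diol
Product: 7 (13R)-9α,13-epoxylabd-14-ene-7β,8β-diol, via 8β,9β-epoxy diol 6 (not isolated)
Conditions: VO(acac)2 (5 mol %), t-BuOOH (decane, 1.2 equiv), CH2Cl2, 0 °C; then CSA (10 mol %), 0 °C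
Reagents that add atoms: tert-butyl hydroperoxide, CC(C)(C)OO
Why: Hydroxyl-directed vanadium epoxidation delivers oxygen syn to the 7β-OH onto the electron-rich tetrasubstituted olefin (β face, setting C8, as for steroidal 4-en-3β-ols despite the angular methyl), and the 13-OH then opens the epoxide at C9 in an acid-catalysed 5-exo-tet, trans-diaxial (Fürst–Plattner) manner with inversion, which sets the 9α-oxygen and mirrors the cyclization of linalool epoxide to furanoid linalool oxide.

Step 6
Reactants: 7 (13R)-9α,13-epoxylabd-14-ene-7β,8β-diol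
Product: 8 (13R)-7β-(tert-butyldimethylsilyloxy)-9α,13-epoxylabd-14-en-8β-ol
Conditions: TBSOTf (1.2 equiv), 2,6-lutidine, CH2Cl2, −78 → 0 °C
Reagents that add atoms: tert-butyldimethylsilyl triflate, CC(C)(C)[Si](C)(C)OS(=O)(=O)C(F)(F)F
Why: Silyl ether formation is expected only at the secondary equatorial 7β-OH, because the axial tertiary 8β-OH is flanked by quaternary C9 and lies 1,3-diaxial to the C20 methyl, and it parks C7 at the alcohol level so that the later hydride step cannot touch it.

Step 7
Reactants: 8 (13R)-7β-(tert-butyldimethylsilyloxy)-9α,13-epoxylabd-14-en-8β-ol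
Product: 10 (13R)-7β-(tert-butyldimethylsilyloxy)-9α,13-epoxylabdane-8β,15-diol, via B-alkyl-9-BBN adduct 9 (not isolated)
Conditions: 9-BBN-H (3 equiv), THF, rt → 45 °C; then aq NaOH, H2O2, 0 °C → rt
Reagents that add atoms: 9-borabicyclo[3.3.1]nonane, B1C2CCCC1CCC2 (boron unit of 9); hydrogen peroxide, OO (oxygen of 10)
Why: Brown hydroboration–oxidation with bulky 9-BBN places boron on terminal C15 of the only olefin (anti-Markovnikov, next to quaternary C13), and alkaline peroxide replaces boron by OH without touching C13.

Step 8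
Reactants: 10 (13R)-7β-(tert-butyldimethylsilyloxy)-9α,13-epoxylabdane-8β,15-diol
Product: 11 (13R)-7β-(tert-butyldimethylsilyloxy)-9α,13-epoxy-8β-hydroxylabdan-15-oic acid
Conditions: TEMPO (20 mol %), PhI(OAc)2 (2.5 equiv), MeCN–H2O (1:1), rt
Reagents that add atoms: water, O
Why: Oxoammonium (TEMPO/PhI(OAc)2) oxidation in aqueous acetonitrile carries the unhindered primary alcohol through the aldehyde hydrate to the acid under conditions too mild for β-elimination of the C13 ether or loss of the silyl group.

Step 9
Reactants: 11 (13R)-7β-(tert-butyldimethylsilyloxy)-9α,13-epoxy-8β-hydroxylabdan-15-oic acid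
Product: 12 (13R)-7β-(tert-butyldimethylsilyloxy)-9α,13-epoxy-8β-hydroxylabdan-15,16-olide (spiro-γ-lactone)
Conditions: Pd(OAc)2 (10 mol %), N-acetyl-tert-leucine (20 mol %), NaOAc (0.5 equiv), t-BuOOH (2 equiv), HFIP, 70 °C
Reagents that add atoms: none
Why: The carboxylate of 11 binds Pd(II) and, assisted by the mono-N-protected amino acid ligand, a concerted metalation–deprotonation cleaves one C16–H bond to give a six-membered palladacycle (Pd–O–C15–C14–C13–C16), which t-BuOOH oxidises to Pd(IV) before C16–O reductive elimination releases the γ-lactone. The closest known reaction type is the carboxylate-directed Pd(II)/Pd(IV) lactonization of free, β-quaternary aliphatic acids at a γ-methyl group, with manganese-catalysed γ-lactonization of primary C–H bonds as its radical counterpart. The single ring closed is the five-membered ring O–C16–C13–C14–C15, formally by a 5-exo-tet attack of the carboxylate oxygen on the Pd(IV)-bound C16H2. No stereocentre is created: C13 keeps all four of its bonds, so its manool-derived R configuration becomes the spiro configuration, with C16 on the C8 side and C14 on the C10 side of the oxolane. The step needs site selectivity, which the substrate secures: C13 is fully substituted (no β-C–H, hence no five-membered palladacycle and no dehydrogenation), the only γ-C–H bonds are those of the C16 methyl and the ring methylene C12, and concerted metalation strongly prefers the primary, freely rotating methyl. Loss of the β-alkoxide O9 from the palladacycle is held back by chelation (no syn-coplanar Pd–C16–C13–O9 arrangement), and no olefin, ketone or ester is present to interfere because the vinyl group has been used up and C7 is parked as its silyl ether.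

Step 10
Reactants: 12 spiro-γ-lactone
Product: 13 (13R)-7β-(tert-butyldimethylsilyloxy)-9α,13;15,16-diepoxylabdane-8β,15-diol (lactol, both C15 anomers)
Conditions: DIBAL-H (2.5 equiv), CH2Cl2, −78 °C; aq Rochelle salt
Reagents that add atoms: none
Why: DIBAL-H reduction of a γ-lactone stops at the tetrahedral aluminium lactolate at −78 °C (one further equivalent being consumed by the 8-OH), which gives the lactol as an inconsequential mixture of C15 anomers.

Step 11
Reactants: 13 lactol
Product: 15 (13R)-7β-(tert-butyldimethylsilyloxy)-9α,13;15,16-diepoxylabd-14-en-8β-ol, via lactol mesylate 14 (not isolated)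
Conditions: MsCl (1.5 equiv), Et3N (6 equiv), CH2Cl2, −20 → 40 °C; Et3N-deactivated silica
Reagents that add atoms: methanesulfonyl chloride, CS(=O)(=O)Cl (mesyl group of 14 only)
Why: Mesylation of the lactol hydroxyl, loss of mesylate through the C15 oxocarbenium ion and removal of a C14 proton by Et3N is the standard lactol-to-cyclic-enol-ether (glycal-type) dehydration, C14=C15 being the only possible position because the ring oxygen and quaternary C13 flank these two carbons, and the basic medium protects the acid-labile product.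

Step 12
Reactants: 15 silylated dihydrofuran
Product: 16 (13R)-9α,13;15,16-diepoxylabd-14-ene-7β,8β-diol
Conditions: TBAF (3 equiv), THF, rt → 45 °C
Reagents that add atoms: none
Why: Fluoride-induced desilylation is non-acidic and therefore compatible with the enol ether and its allylic C13–O bond.

Step 13
Reactants: 16 (13R)-9α,13;15,16-diepoxylabd-14-ene-7β,8β-diol
Product: 17 (13R)-8β-hydroxy-9α,13;15,16-diepoxylabd-14-en-7-one
Conditions: SO3·pyridine (4 equiv), DMSO, Et3N, CH2Cl2, 0 °C → rt
Reagents that add atoms: none
Why: Parikh–Doering oxidation converts the secondary 7β-alcohol into the ketone in an amine-buffered medium without cleaving the vicinal diol or attacking the enol ether, the tertiary 8β-OH being inert.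

Step 14
Reactants: 17 (13R)-8β-hydroxy-9α,13;15,16-diepoxylabd-14-en-7-one
Product: 19 (13R)-8β-acetoxy-9α,13;15,16-diepoxylabd-14-en-7-one (target), via lithium 8β-alkoxide 18 (not isolated)
Conditions: LiHMDS (1.05 equiv), THF, −78 °C; then Ac2O (1.5 equiv), −78 → 0 °C; pH 7 buffer
Reagents that add atoms: lithium hexamethyldisilazide, [Li+].C[Si](C)(C)[N-][Si](C)(C)C (lithium of 18); acetic anhydride, CC(=O)OC(C)=O
Why: O-Acylation of the preformed lithium alkoxide, the usual method for hindered tertiary alcohols in base-tolerant polyfunctional substrates, acetylates the axial 8β-oxygen with retention because no bond to C8 is broken, one equivalent of base taking the OH proton in preference to a C6 proton.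

**Compound list**
1 | (+)-manool, (13R)-labda-8(17),14-dien-13-ol | C=C1CC[C@H]2C(C)(C)CCC[C@]2(C)[C@H]1CC[C@](C)(C=C)O | starting material
2 | (13R)-labda-8(17),14-diene-7α,13-diol | C=C1[C@H](O)C[C@H]2C(C)(C)CCC[C@]2(C)[C@H]1CC[C@](C)(C=C)O | intermediate
3 | (13R)-13-hydroxylabda-8(17),14-dien-7-one | C=C1C(=O)C[C@H]2C(C)(C)CCC[C@]2(C)[C@H]1CC[C@](C)(C=C)O | intermediate
4 | (13R)-13-hydroxylabda-8,14-dien-7-one | CC1=C(CC[C@](C)(C=C)O)[C@@]2(C)CCCC(C)(C)[C@@H]2CC1=O | intermediate
5 | (13R)-labda-8,14-diene-7β,13-diol | CC1=C(CC[C@](C)(C=C)O)[C@@]2(C)CCCC(C)(C)[C@@H]2C[C@@H]1O | intermediate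
6 | (13R)-8β,9β-epoxylabd-14-ene-7β,13-diol (not isolated) | C[C@@]12O[C@]1(CC[C@](C)(C=C)O)[C@@]3(C)CCCC(C)(C)[C@@H]3C[C@@H]2O | intermediate
7 | (13R)-9α,13-epoxylabd-14-ene-7β,8β-diol | O[C@@]1(C)[C@@H](O)C[C@H]2C(C)(C)CCC[C@]2(C)[C@@]12CC[C@](C)(C=C)O2 | intermediate
8 | (13R)-7β-(tert-butyldimethylsilyloxy)-9α,13-epoxylabd-14-en-8β-ol | O[C@@]1(C)[C@@H](O[Si](C)(C)C(C)(C)C)C[C@H]2C(C)(C)CCC[C@]2(C)[C@@]12CC[C@](C)(C=C)O2 | intermediate
9 | B-(labdan-15-yl)-9-BBN adduct of 8 (not isolated) | O[C@@]1(C)[C@@H](O[Si](C)(C)C(C)(C)C)C[C@H]2C(C)(C)CCC[C@]2(C)[C@@]12CC[C@](C)(CCB3C4CCCC3CCC4)O2 | intermediate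
10 | (13R)-7β-(tert-butyldimethylsilyloxy)-9α,13-epoxylabdane-8β,15-diol | O[C@@]1(C)[C@@H](O[Si](C)(C)C(C)(C)C)C[C@H]2C(C)(C)CCC[C@]2(C)[C@@]12CC[C@](C)(CCO)O2 | intermediate
11 | (13R)-7β-(tert-butyldimethylsilyloxy)-9α,13-epoxy-8β-hydroxylabdan-15-oic acid | O[C@@]1(C)[C@@H](O[Si](C)(C)C(C)(C)C)C[C@H]2C(C)(C)CCC[C@]2(C)[C@@]12CC[C@](C)(CC(=O)O)O2 | intermediate
12 | (13R)-7β-(tert-butyldimethylsilyloxy)-9α,13-epoxy-8β-hydroxylabdan-15,16-olide | O[C@@]1(C)[C@@H](O[Si](C)(C)C(C)(C)C)C[C@H]2C(C)(C)CCC[C@]2(C)[C@@]12CC[C@]1(CC(=O)OC1)O2 | intermediate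
13 | (13R)-7β-(tert-butyldimethylsilyloxy)-9α,13;15,16-diepoxylabdane-8β,15-diol (C15 anomers) | O[C@@]1(C)[C@@H](O[Si](C)(C)C(C)(C)C)C[C@H]2C(C)(C)CCC[C@]2(C)[C@@]12CC[C@]1(CC(O)OC1)O2 | intermediate
14 | 15-O-mesylate of lactol 13 (not isolated) | O[C@@]1(C)[C@@H](O[Si](C)(C)C(C)(C)C)C[C@H]2C(C)(C)CCC[C@]2(C)[C@@]12CC[C@]1(CC(OS(C)(=O)=O)OC1)O2 | intermediate
15 | (13R)-7β-(tert-butyldimethylsilyloxy)-9α,13;15,16-diepoxylabd-14-en-8β-ol | O[C@@]1(C)[C@@H](O[Si](C)(C)C(C)(C)C)C[C@H]2C(C)(C)CCC[C@]2(C)[C@@]12CC[C@]1(C=COC1)O2 | intermediate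
16 | (13R)-9α,13;15,16-diepoxylabd-14-ene-7β,8β-diol | O[C@@]1(C)[C@@H](O)C[C@H]2C(C)(C)CCC[C@]2(C)[C@@]12CC[C@]1(C=COC1)O2 | intermediate
17 | (13R)-8β-hydroxy-9α,13;15,16-diepoxylabd-14-en-7-one | O[C@@]1(C)C(=O)C[C@H]2C(C)(C)CCC[C@]2(C)[C@@]12CC[C@]1(C=COC1)O2 | intermediate
18 | lithium 8β-alkoxide of 17 (not isolated) | [Li+].[O-][C@@]1(C)C(=O)C[C@H]2C(C)(C)CCC[C@]2(C)[C@@]12CC[C@]1(C=COC1)O2 | intermediate
19 | (13R)-8β-acetoxy-9α,13;15,16-diepoxylabd-14-en-7-one | CC(=O)O[C@@]1(C)C(=O)C[C@H]2C(C)(C)CCC[C@]2(C)[C@@]12CC[C@]1(C=COC1)O2 | target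

Total step count: 14. Longest linear sequence: 14 steps (1 → 19).

**Steps most likely to fail**

**Step 9.** Palladation of the hindered C16 methyl may be too slow. Metalation at C12–H, β-alkoxide loss with opening of the oxolane, or desilylation in hot HFIP could then take over.
The fallback replaces carboxylate-directed palladation by alcohol-directed C–H silylation. It sets out from 10 and comes back at 12.
- Dehydrogenative silylation of the primary alcohol with Et2SiH2 ([Ir(cod)OMe]2 cat., THF) should give the diethylhydrosilyl ether F1.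
- Rhodium/Xantphos-catalysed intramolecular C–H silylation with norbornene as hydrogen acceptor is selective for primary C–H bonds. It should close the spiro-1,2-oxasilinane F2 at the C16 methyl, since γ-carbon C13 has no hydrogen.
- Tamao–Fleming oxidation (H2O2, KHCO3, THF–MeOH) should give the 15,16-diol F3.
- TEMPO/PhI(OAc)2 in CH2Cl2 should oxidise the less hindered C15 carbinol first and carry the resulting lactol on to lactone 12.

**Step 3.** The isomerization may stall short of the endocyclic enone. The hot metal hydride medium may also cause hydrosilylation or ionization and transposition of the tertiary allylic alcohol.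
The fallback moves the double bond by an enolate–selenoxide sequence. It sets out from 3 and comes back at 4.
- Conjugate reduction with L-Selectride (THF, −78 °C, extra equivalent for the OH) gives the C7–C8 enolate regiospecifically.
- Trapping with PhSeBr from the less hindered α face should give the 8α-phenylselanyl ketone F4.
- Oxidation (H2O2, pyridine, CH2Cl2, 0 °C) should trigger selenoxide syn elimination towards the cis-disposed 9α-hydrogen and give 4.

**Step 14.** Acylation of the axial, doubly flanked alkoxide may be so slow that enolization at C6, O-acetylation of the enolate or an α-ketol shift competes.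
The fallback changes the order so that the acetate is put on while no ketone is present. It sets out from 15 and comes back at 19.
- Deprotonation of 15 with KHMDS and quenching with Ac2O (THF, −78 → 25 °C, excess reagents allowed) should give the 8β-acetate 7β-silyl ether F5.
- Desilylation with AcOH-buffered TBAF, which suppresses acyl migration to O7, should give the 8β-acetoxy-7β-alcohol F6.
- F6 is oxidised at once under Parikh–Doering conditions to 19.

Further compounds
F1 | step 9 | 15-O-diethylhydrosilyl ether of 10 | O[C@@]1(C)[C@@H](O[Si](C)(C)C(C)(C)C)C[C@H]2C(C)(C)CCC[C@]2(C)[C@@]12CC[C@](C)(CCO[SiH](CC)CC)O2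
F2 | step 9 | spiro-1,2-oxasilinane (Si bridging O15 and C16) | O[C@@]1(C)[C@@H](O[Si](C)(C)C(C)(C)C)C[C@H]2C(C)(C)CCC[C@]2(C)[C@@]12CC[C@]1(CCO[Si](CC)(CC)C1)O2
F3 | step 9 | (13R)-7β-(tert-butyldimethylsilyloxy)-9α,13-epoxylabdane-8β,15,16-triol | O[C@@]1(C)[C@@H](O[Si](C)(C)C(C)(C)C)C[C@H]2C(C)(C)CCC[C@]2(C)[C@@]12CC[C@](CO)(CCO)O2
F4 | step 3 | (13R)-13-hydroxy-8α-(phenylselanyl)labd-14-en-7-one | C[C@@]1([Se]c2ccccc2)C(=O)C[C@H]2C(C)(C)CCC[C@]2(C)[C@H]1CC[C@](C)(C=C)O
F5 | step 14 | (13R)-8β-acetoxy-7β-(tert-butyldimethylsilyloxy)-9α,13;15,16-diepoxylabd-14-ene | CC(=O)O[C@@]1(C)[C@@H](O[Si](C)(C)C(C)(C)C)C[C@H]2C(C)(C)CCC[C@]2(C)[C@@]12CC[C@]1(C=COC1)O2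
F6 | step 14 | (13R)-8β-acetoxy-9α,13;15,16-diepoxylabd-14-en-7β-ol | CC(=O)O[C@@]1(C)[C@@H](O)C[C@H]2C(C)(C)CCC[C@]2(C)[C@@]12CC[C@]1(C=COC1)O2
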